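The runs come from a simulation for an exercise, noise included.

At late times in the south run, by 25.0 min, left-handed product stands at 34% and right-handed product at 1%. The end excess depends on the share each product takes, not on how far a flask has gone, provided that share holds.

| setting | south | Monday's | Saturday's |
|---|---|---|---|
| left-handed substrate | 1.3 M | 0.84 M | 0.84 M |
| right-handed substrate | 1.3 M | 0.84 M | 0.84 M |
| coupling partner | 2.1 M | 2.10 M | 2.10 M |
| free catalyst | 47 mM | 47 mM | 25 mM |
| remark | run made earlier |  |  |
| time |  | 40 min | 40 min |

south run (percent of the left-handed substrate and right-handed substrate together charged)

| time / min | left-handed product / % | right-handed product / % |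
|---|---|---|
| 2.00 | 7 | 1 |
| 3.00 | 8 | 1 |
| 5.00 | 15 | 2 |
| 8.00 | 17 | 0 |
| 15.0 | 29 | 0 |
| 25.0 | 34 | 1 |

(readings scatter by 2 percentage points)

- free catalyst is single-handed; left-handed substrate and right-handed substrate are mirror images of each other, charged as a racemate, each of them at the stated concentration
- an excess is the difference of the two amounts in percent of their sum
- an excess is below zero if the other one leads
- no earlier run changes the charge of free catalyst; that part of a forecast is a guess

- the flask that ends with the higher excess of left-handed product over right-handed product in the product, or "neither" when 2 percentage points or less lies between them (Monday's / Saturday's / neither)
- excess of left-handed product over right-handed product in the product at the end, Monday's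
- excess of left-handed product over right-handed product in the product at the end, Saturday's

I read the table column against column. The rows up to 5.00 min give an excess of 76.5%, and the later rows give 97.5%. That is a rise, but a loose one: the right-handed column never tops 2%, and one reading scatters by 2 percentage points. What I can say is that the excess shows no fall.

So I take it as flat and pool the table. The whole table gives 91.3%, and I carry this pooled excess, the difference of the column sums in percent of their total.

A flat excess means a constant ratio of the two product rates, a selectivity factor. If [free catalyst] multiplies both rates alike, it cancels from that ratio, and time drops out while the two substrates stay level. The catalyst part is a guess, since no earlier run changes it. I therefore put both flasks near 91.3%, with no gap above 2 points: neither.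

The forecast differs, with 90% for Monday's, 93% for Saturday's and Saturday's ahead, on the ground "Lower conversion keeps the excess higher".

The flasks give 93.0% for Monday's and 93.1% for Saturday's, so the answer is neither.

    coupling partner ⇌ dormant form (K = 0.160, k = 1.00 /h)
    2 coupling partner → self-condensation product (k = 0.0430 /M/h)
    coupling partner + free catalyst + right-handed substrate → free catalyst + right-handed product (k = 1.40 /M²/h)
    coupling partner + free catalyst + left-handed substrate → free catalyst + left-handed product (k = 40.0 /M²/h)
    2 free catalyst → spent catalyst (k = 6.20 /M/h)
    left-handed substrate ⇌ right-handed substrate (k = 40.0 /h)

In Monday's the relaxation half-life of the two substrates by their interconversion alone is 0.520 min, and at 40.0 min that flask holds 24.1% left-handed and 24.5% right-handed substrate, level as the rule requires. The neighbouring flask is Monday's with 0.019 M of free catalyst. The same reckoning puts its excess at the pooled 91.3%, the figure it gave for Monday's. That neighbour ends with 29.9% left-handed product and 1.06% right-handed product, an excess of 93.1%.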